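**Plan**

- Locants: the right-hand decalin is ring A (C1'–C5', C10') and ring B (C5'–C10'), with benzylic carbon C11'. The left-hand decalin (rings C and D), the linker C11–C12 and C13/C16 keep labdane numbers, so C13 = C4' and C16 = the methyl group on C4'.
- Cuts: (1) the two aryl O–S bonds; (2) C11'–aryl (B-alkyl Suzuki–Miyaura) and the ring B alkene and methyl, back to a C9' ketone; (3) C4'–C5', by a retro 1,2-shift that contracts ring A to a cyclopentane; (4) C3'–C4', a carbonyl addition that divides the molecule into a C18 and a C12 half.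
- Enabling feature: the quaternary C4' of ring A bears one methyl group and the linker, and it lies between a bare methylene (C3') and the ring-fusion carbon C5'. C4', its methyl, the linker and rings C and D are together the methyl ketone left by degradation of manool. This carbon can be inserted between C3' and C5' of a hydrindenone whose C5'=C6' bond is the migrating group.
- Forward: rings C and D come from manool, with C8 rebuilt by ozonolysis and Grignard addition. Ring B is 2-methylcyclohexane-1,3-dione, and the five-membered forerunner of ring A is closed by a carbene-catalysed benzoin reaction. After Shapiro union and the five-to-six ring expansion, the alkene and ketone helpers are removed, ring B is elaborated and arylated, and the hydroquinone is sulfated.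
- Stereochemistry: C5, C9 and C10 come from manool, C8 from equatorial attack on the C8 ketone, and C10' from catalyst-controlled desymmetrisation. C3' (temporary), C4', C5' and C9' are all relayed from the β-methyl group on C10'.

Key step: step 10

Assumption: the target is taken as the free bis(hydrogen sulfate) as drawn. It is released from its pyridinium salt by cation exchange in the last step and would be stored as a salt.

**Step 1**
Reactants: 1 (+)-manool
Product: 2 14,15-dinorlabd-8(17)-en-13-one
Conditions: KMnO4, MgSO4, acetone/H2O, 0 °C to rt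
Reagents that add atoms: none
Why: Permanganate degradation of a tertiary vinyl carbinol (glycol formation, C–C cleavage, oxidative decarboxylation) should excise C14 and C15 and leave the C13 methyl ketone, because the monosubstituted vinyl group is far more accessible than the hindered exocyclic C8=C17 bond.

**Step 2**
Reactants: 2 14,15-dinorlabd-8(17)-en-13-one
Product: 3 14,15,17-trinorlabdane-8,13-dione
Conditions: O3, CH2Cl2/MeOH, −78 °C; Me2S, −78 °C to rt
Reagents that add atoms: ozone, [O-][O+]=O
Why: Ozonolysis with reductive work-up turns the only alkene into the C8 ketone, and C9 keeps its more stable equatorial side chain.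

**Step 3**
Reactants: 3 14,15,17-trinorlabdane-8,13-dione
Product: 4 13-(E)-trisylhydrazone of dione 3
Conditions: 2,4,6-triisopropylbenzenesulfonohydrazide (1.0 equiv), cat. HCl, THF, rt
Reagents that add atoms: 2,4,6-triisopropylbenzenesulfonohydrazide, NNS(=O)(=O)c1c(C(C)C)cc(C(C)C)cc1C(C)C
Why: Hydrazone condensation should be chemoselective for the unhindered methyl ketone over the α-branched ring ketone, so it masks C13 and installs the Shapiro handle in one operation.

**Step 4**
Reactants: 4 13-(E)-trisylhydrazone of dione 3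
Product: 5 (E)-trisylhydrazone of 8β-hydroxy-8α-methyl-14,15,17-trinorlabdan-13-one
Conditions: MeMgBr (4 equiv), THF/Et2O, −78 to 0 °C; aq NH4Cl
Reagents that add atoms: methylmagnesium bromide, C[Mg]Br
Why: In this Grignard 1,2-addition the N-magnesiated hydrazone is inert, and axial approach to the C8 carbonyl is blocked by the syn-axial C10 methyl group, so methyl should enter equatorially from the α face and give the axial 8β-alcohol.

**Step 5**
Reactants: 6 2-methylcyclohexane-1,3-dione; 7 acrolein
Product: 8 3-(1-methyl-2,6-dioxocyclohexyl)propanal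
Conditions: H2O, rt
Reagents that add atoms: none
Why: Michael addition of the stabilised enol of the 1,3-dione to acrolein builds the achiral quaternary carbon (later C10') with its C1'–C2'–C3' arm.

**Step 6**
Reactants: 8 3-(1-methyl-2,6-dioxocyclohexyl)propanal
Product: 9 (3aS,7aR)-7a-hydroxy-3a-methylhexahydro-1H-indene-1,4(2H)-dione
Conditions: aminoindanol-derived N-pentafluorophenyl triazolium tetrafluoroborate (10 mol %, the enantiomer that gives the 3aS product), Et3N (10 mol %), CH2Cl2, rt
Reagents that add atoms: none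
Why: In this intramolecular crossed benzoin reaction (5-exo-trig attack of the Breslow intermediate at C3' on a ring ketone) the chiral carbene selects one of the two enantiotopic ketones, so it sets C10' and closes the cis-fused five-membered forerunner of ring A.

**Step 7**
Reactants: 9 (3aS,7aR)-7a-hydroxy-3a-methylhexahydro-1H-indene-1,4(2H)-dione
Product: 10 (S)-3a-methyl-2,3,5,6-tetrahydro-1H-indene-1,4(3aH)-dione
Conditions: SOCl2, pyridine, 0 °C
Reagents that add atoms: none
Why: E2 dehydration through the chlorosulfite is regiochemically unambiguous because only C6' carries a β-hydrogen, and it gives the C3' enone with the C5'=C6' bond.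

**Step 8**
Reactants: 10 (S)-3a-methyl-2,3,5,6-tetrahydro-1H-indene-1,4(3aH)-dione
Product: 11 C9' ethylene ketal of enedione 10
Conditions: ethylene glycol, p-TsOH (cat.), 4 Å molecular sieves, rt
Reagents that add atoms: ethylene glycol, OCCO
Why: Acid-catalysed ketalisation should select the saturated C9' ketone over the less electrophilic conjugated C3' carbonyl, as in related bicyclic enediones.

**Step 9**
Reactants: 5 (E)-trisylhydrazone of 8β-hydroxy-8α-methyl-14,15,17-trinorlabdan-13-one; 11 C9' ethylene ketal of enedione 10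
Product: 13 bis-allylic 3'β-alcohol bearing the C4'(=CH2) side chain on the α face, via dilithiated vinyllithium 12 (not isolated)
Conditions: n-BuLi (3.3 equiv), THF, −78 to 0 °C (loss of N2); anhydrous CeCl3, −78 °C; then 11, −78 °C; aq NH4Cl
Reagents that add atoms: n-butyllithium, [Li]CCCC (lithium stays only in intermediate 12)
Why: The Shapiro reaction (deprotonation of the E-hydrazone on its methyl side gives the 1-alken-2-yl lithium) is followed by organocerium 1,2-addition, in which the nucleophile should reach C3' from the α face, opposite the β-methyl on C10' that stands 1,3 to the carbonyl, and so set the temporary 3'β-carbinol centre.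

**Step 10**
Reactants: 13 bis-allylic 3'β-alcohol bearing the C4'(=CH2) side chain on the α face
Product: 14 ring-expanded 3'-ketone (4'α-methyl, 4'β-chain, C5'=C6', C9' ketal)
Conditions: [N,N'-bis(3,5-di-tert-butylsalicylidene)-1,2-cyclohexanediaminato]cobalt (divalent cobalt, 5 mol %), N-fluoro-2,4,6-trimethylpyridinium triflate (1.2 equiv), PhSiH3 (1.2 equiv), PhCF3, 0 °C to rt
Reagents that add atoms: none
Why: A cobalt hydride delivers a hydrogen atom to the terminal CH2 of the 1,1-disubstituted alkene (this carbon becomes the C4' methyl group); the tertiary C4' radical, as such or after oxidation to the alkylcobalt or cation level, bonds to C5' of the neighbouring C5'=C6' bond, the transient cyclopropane reopens by cleavage of C3'–C5', and the C3' ketyl or oxocarbenium collapses to the ketone, the closest known reaction types being the hydrogen-atom-transfer-initiated radical–polar crossover semipinacol rearrangement of tertiary allylic alcohols and the radical 1,2-vinyl shift. Ring A is thus not closed by a cyclisation but arises from the cyclopentane C1'–C2'–C3'–C5'–C10' by insertion of C4' (transient 3-exo-trig closure, then ring opening), driven by loss of cyclopentane strain and by C=O formation. The only new stereocentre, C4', is controlled by the C3' carbinol centre: C4' hangs on the α face and must bond to the α lobe of C5', and in the bicyclo[3.1.0]-like transition state the long C12 chain should take the exo position next to the small hydroxyl group (least A1,2 strain) while the new methyl lies endo under the five-membered ring, so that exo becomes β (axial) and endo becomes α as C4' swings into the ring plane. The step needs chemoselective hydrogen-atom transfer (the 1,1-disubstituted alkene reacts much faster than the hindered trisubstituted C5'=C6'), migration of C5' and not C2' (only the sp2 carbon has the bridged pathway) and no ionisation of the bis-allylic alcohol (no Brønsted acid is present and the liberated collidine buffers the medium).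

**Step 11**
Reactants: 14 ring-expanded 3'-ketone (4'α-methyl, 4'β-chain, C5'=C6', C9' ketal)
Product: 15 trans-decalone (5'α-H, 3'-ketone, C9' ketal)
Conditions: Mn(dpm)3 (10 mol %), PhSiH3 (2 equiv), t-BuOOH (1.5 equiv), i-PrOH, rt
Reagents that add atoms: none
Why: In this hydrogen-atom-transfer hydrogenation the first hydrogen goes to the less hindered C6', and the tertiary C5' radical should take the second hydrogen axially on the α face, away from the axial C10' methyl and the axial C4' chain, which gives the trans ring fusion.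

**Step 12**
Reactants: 15 trans-decalone (5'α-H, 3'-ketone, C9' ketal)
Product: 16 3'-deoxo ketal
Conditions: N2H4·H2O, KOH, diethylene glycol, 130 °C then 210 °C
Reagents that add atoms: none
Why: Wolff–Kishner reduction (Huang-Minlon conditions) is the standard way to remove a 3-ketone next to a quaternary C4 in terpenoids, and it leaves the ketal, the tertiary alcohol and all (non-enolisable) stereocentres untouched.

**Step 13**
Reactants: 16 3'-deoxo ketal
Product: 17 9'-ketone
Conditions: 2 M HCl, THF, rt to 40 °C
Reagents that add atoms: water, O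
Why: Acid hydrolysis of the dioxolane frees the C9' ketone under conditions that a tertiary alcohol of this type should tolerate.

**Step 14**
Reactants: 17 9'-ketone
Product: 18 8'α-methyl-9'-ketone
Conditions: LDA (2.5 equiv), THF, −78 °C; MeI, −78 to 0 °C
Reagents that add atoms: iodomethane, CI
Why: Enolate alkylation can occur only at C8' because C10' is quaternary, and the configuration at C8' (expected equatorial) is erased in the next step.

**Step 15**
Reactants: 18 8'α-methyl-9'-ketone
Product: 19 8'-methyl-7'-en-9'-one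
Conditions: IBX (3 equiv), DMSO/fluorobenzene, 75 °C
Reagents that add atoms: none
Why: IBX dehydrogenation of the ketone through its only possible enol gives the more stable endocyclic 2-methyl enone and so places the C7'=C8' bond and the C8' methyl group of the target.

**Step 16**
Reactants: 19 8'-methyl-7'-en-9'-one
Product: 21 7',9'(11')-diene, via β-hydroxysilane 20 (not isolated)
Conditions: Me3SiCH2Li (3 equiv), THF, −78 to 0 °C; aq NH4Cl; crude adduct, KH, THF, rt
Reagents that add atoms: (trimethylsilyl)methyllithium, [Li]C[Si](C)(C)C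
Why: Peterson olefination uses a small, non-basic nucleophile that adds 1,2 even to this 2,6,6-trisubstituted enone, and base-induced syn elimination avoids acid at the tertiary allylic alcohol stage.

**Step 17**
Reactants: 21 7',9'(11')-diene; 22 2-bromo-1,4-dimethoxybenzene
Product: 24 hydroquinone dimethyl ether, via B-alkyl-9-BBN 23 (not isolated)
Conditions: 9-BBN, THF, 65 °C; then 22, Pd(dppf)Cl2 (5 mol %), AsPh3, Cs2CO3, DMF/H2O, 50 °C
Reagents that add atoms: 9-borabicyclo[3.3.1]nonane, B1C2CCCC1CCC2 (boron stays only in intermediate 23)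
Why: Hydroboration followed by B-alkyl Suzuki–Miyaura coupling should work because 9-BBN selects the 1,1-disubstituted alkene over the trisubstituted one and delivers hydrogen to C9' from the α face opposite the C10' methyl, which makes the C11' arm β (equatorial).

**Step 18**
Reactants: 24 hydroquinone dimethyl ether
Product: 26 hydroquinone, via benzoquinone 25 (not isolated)
Conditions: (NH4)2Ce(NO3)6 (2.5 equiv), MeCN/H2O, 0 °C; then Na2S2O4, THF/H2O, rt
Reagents that add atoms: water, O
Why: Oxidative demethylation by tetravalent cerium followed by dithionite reduction is the usual mild release of a hydroquinone, and it spares the trisubstituted alkene and the tertiary alcohol.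

**Step 19**
Reactants: 26 hydroquinone
Product: 28 CNP0471499.2 (target), via bis(pyridinium) salt 27 (not isolated)
Conditions: SO3·pyridine (6 equiv), pyridine, rt; then strong-acid cation-exchange resin (H+ form), MeOH/H2O, 0 °C
Reagents that add atoms: sulfur trioxide–pyridine complex, [O-]S(=O)(=O)[n+]1ccccc1
Why: O-sulfation with the sulfur trioxide–amine complex should take both phenols, while the axial tertiary 8β-alcohol is too hindered to react at room temperature.

**Compound list**

1 | (+)-manool, (13R)-labda-8(17),14-dien-13-ol | C=C[C@](C)(O)CC[C@@H]1[C@@]2(C)CCCC(C)(C)[C@@H]2CCC1=C | starting material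
2 | 14,15-dinorlabd-8(17)-en-13-one | CC(=O)CC[C@@H]1[C@@]2(C)CCCC(C)(C)[C@@H]2CCC1=C | intermediate
3 | 14,15,17-trinorlabdane-8,13-dione | CC(=O)CC[C@@H]1[C@@]2(C)CCCC(C)(C)[C@@H]2CCC1=O | intermediate
4 | 13-(E)-(2,4,6-triisopropylbenzenesulfonyl)hydrazone of dione 3, C8 ketone free | C/C(CC[C@@H]1[C@@]2(C)CCCC(C)(C)[C@@H]2CCC1=O)=N\NS(=O)(=O)c1c(C(C)C)cc(C(C)C)cc1C(C)C | intermediate
5 | (E)-trisylhydrazone of 8β-hydroxy-8α-methyl-14,15,17-trinorlabdan-13-one (OH axial, CH3 equatorial) | C/C(CC[C@@H]1[C@@]2(C)CCCC(C)(C)[C@@H]2CC[C@]1(C)O)=N\NS(=O)(=O)c1c(C(C)C)cc(C(C)C)cc1C(C)C | intermediate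
6 | 2-methylcyclohexane-1,3-dione | CC1C(=O)CCCC1=O | starting material
7 | acrolein | C=CC=O | starting material
8 | 3-(1-methyl-2,6-dioxocyclohexyl)propanal | CC1(CCC=O)C(=O)CCCC1=O | intermediate
9 | (3aS,7aR)-7a-hydroxy-3a-methylhexahydro-1H-indene-1,4(2H)-dione, cis-fused, OH and CH3 cis | O=C1CCC[C@]2(O)C(=O)CC[C@]12C | intermediate
10 | (S)-3a-methyl-2,3,5,6-tetrahydro-1H-indene-1,4(3aH)-dione (C3' enone, C5'=C6', C9' ketone) | O=C1CC[C@@]2(C)C1=CCCC2=O | intermediate
11 | C9' ethylene ketal of 10 | O=C1CC[C@@]2(C)C1=CCCC23OCCO3 | intermediate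
12 | dilithio species: C13 (= C4') vinyllithium and C8 lithium alkoxide | [Li]C(=C)CC[C@@H]1[C@@]2(C)CCCC(C)(C)[C@@H]2CC[C@]1(C)O[Li] | intermediate
13 | bis-allylic alcohol: 3'β-OH, 3'α-C4'(=CH2)–C12–C11–left half, C5'=C6', 10'β-CH3, C9' ketal | C=C(CC[C@@H]1[C@@]2(C)CCCC(C)(C)[C@@H]2CC[C@]1(C)O)[C@]1(O)CC[C@@]2(C)C1=CCCC23OCCO3 | intermediate
14 | ring-expanded ketone: 3'-oxo, 4'α-CH3, 4'β-chain, C5'=C6', C9' ketal | C1=C2[C@@](C)(CC[C@@H]3[C@@]4(C)CCCC(C)(C)[C@@H]4CC[C@]3(C)O)C(=O)CC[C@]2(C)C2(CC1)OCCO2 | intermediate
15 | trans-decalone: as 14 but 5'α-H, C5'–C6' saturated | C1C[C@H]2[C@@](C)(CC[C@@H]3[C@@]4(C)CCCC(C)(C)[C@@H]4CC[C@]3(C)O)C(=O)CC[C@]2(C)C2(C1)OCCO2 | intermediate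
16 | 3'-deoxo ketal | C1C[C@H]2[C@@](C)(CC[C@@H]3[C@@]4(C)CCCC(C)(C)[C@@H]4CC[C@]3(C)O)CCC[C@]2(C)C2(C1)OCCO2 | intermediate
17 | 9'-ketone | C1C[C@H]2[C@@](C)(CC[C@@H]3[C@@]4(C)CCCC(C)(C)[C@@H]4CC[C@]3(C)O)CCC[C@]2(C)C(=O)C1 | intermediate
18 | 8'α-methyl-9'-ketone | C1C[C@H]2[C@@](C)(CC[C@@H]3[C@@]4(C)CCCC(C)(C)[C@@H]4CC[C@]3(C)O)CCC[C@]2(C)C(=O)[C@@H]1C | intermediate
19 | 8'-methyl-7'-en-9'-one | CC1=CC[C@H]2[C@@](C)(CC[C@@H]3[C@@]4(C)CCCC(C)(C)[C@@H]4CC[C@]3(C)O)CCC[C@]2(C)C1=O | intermediate
20 | 9'β-hydroxy-9'α-(trimethylsilylmethyl) adduct | CC1=CC[C@H]2[C@@](C)(CC[C@@H]3[C@@]4(C)CCCC(C)(C)[C@@H]4CC[C@]3(C)O)CCC[C@]2(C)[C@]1(O)C[Si](C)(C)C | intermediate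
21 | 7',9'(11')-diene (exocyclic methylene on C9') | CC1=CC[C@H]2[C@@](C)(CC[C@@H]3[C@@]4(C)CCCC(C)(C)[C@@H]4CC[C@]3(C)O)CCC[C@]2(C)C1=C | intermediate
22 | 2-bromo-1,4-dimethoxybenzene | COc1ccc(OC)c(Br)c1 | starting material
23 | B-(C11')-alkyl-9-BBN, 9'α-H | CC1=CC[C@H]2[C@@](C)(CC[C@@H]3[C@@]4(C)CCCC(C)(C)[C@@H]4CC[C@]3(C)O)CCC[C@]2(C)[C@H]1CB1C2CCCC1CCC2 | intermediate
24 | hydroquinone dimethyl ether | CC1=CC[C@H]2[C@@](C)(CC[C@@H]3[C@@]4(C)CCCC(C)(C)[C@@H]4CC[C@]3(C)O)CCC[C@]2(C)[C@H]1Cc1cc(OC)ccc1OC | intermediate
25 | 2-substituted 1,4-benzoquinone | CC1=CC[C@H]2[C@@](C)(CC[C@@H]3[C@@]4(C)CCCC(C)(C)[C@@H]4CC[C@]3(C)O)CCC[C@]2(C)[C@H]1CC1=CC(=O)C=CC1=O | intermediate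
26 | hydroquinone | CC1=CC[C@H]2[C@@](C)(CC[C@@H]3[C@@]4(C)CCCC(C)(C)[C@@H]4CC[C@]3(C)O)CCC[C@]2(C)[C@H]1Cc1cc(O)ccc1O | intermediate
27 | bis(pyridinium) bis-sulfate | CC1=CC[C@H]2[C@@](C)(CC[C@@H]3[C@@]4(C)CCCC(C)(C)[C@@H]4CC[C@]3(C)O)CCC[C@]2(C)[C@H]1Cc1cc(OS(=O)(=O)[O-])ccc1OS(=O)(=O)[O-].c1cc[nH+]cc1.c1cc[nH+]cc1 | intermediate
28 | CNP0471499.2 | CC1=CC[C@H]2[C@@](C)(CC[C@@H]3[C@@]4(C)CCCC(C)(C)[C@@H]4CC[C@]3(C)O)CCC[C@]2(C)[C@H]1Cc1cc(OS(=O)(=O)O)ccc1OS(=O)(=O)O | target

**Step count and risks**

Total step count: 19. Longest linear sequence: 15 steps (steps 1–4 or 5–8, then 9–19).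

**Steps most likely to fail**

**Step 10.**
- Risk: the planar C4' centre may discriminate only weakly between the exo and endo placement of chain and methyl (poor facial selectivity), or the C3' hydroxyl may capture C4' (epoxide closure) before C5' migrates.
- Fallback, with the methyl group introduced last, sets out from 13.
- Lemieux–Johnson cleavage (OsO4 cat., NaIO4, 2,6-lutidine, dioxane/H2O) of the less hindered 1,1-disubstituted alkene gives the 3'-hydroxy-4'-ketone F1.
- An α-ketol rearrangement (Al(Ot-Bu)3, toluene, heat, or BF3·OEt2) then moves C5' from C3' to the C4' carbonyl carbon. This is the five-to-six enlargement known as D-homoannulation of 17-hydroxy-20-keto steroids, and it gives the ring-expanded α-ketol F2.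
- Acetylation (Ac2O, DMAP) gives the α-acetoxy ketone F3.
- Li/NH3 cleaves the acetoxy group to the C3'–C4' dienolate regiospecifically. MeI should then enter from the α face, opposite the axial C10' methyl, so the chain is left β.
- The fallback comes back at 14.

**Step 17.**
- Risk: hydroboration of the hindered, conjugated exocyclic alkene may be sluggish or poorly face-selective, and the β-branched alkylborane may transmetalate slowly.
- Fallback sets out from 19.
- Corey–Chaykovsky epoxidation (Me3SI, n-BuLi, THF) from the α face gives the spiro-epoxide F6.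
- Meinwald rearrangement (MgBr2·OEt2, −78 °C) and equilibration give the equatorial 9'β-carbaldehyde F7.
- The aryllithium made from 22 and n-BuLi adds to give the benzylic alcohol F8 (either carbinol epimer).
- 1,1'-Thiocarbonyldiimidazole gives the imidazolylthiocarbonate F9.
- Barton–McCombie reduction (Bu3SnH, AIBN, toluene, reflux) comes back at 24.

**Step 12.**
- Risk: hydrazone formation at the neopentyl C3' ketone under the axial chain may be incomplete, and the forcing temperature may start elimination of the tertiary alcohol.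
- Fallback sets out from 15.
- LiAlH4 (THF, 0 °C) gives the equatorial 3'β-alcohol F4.
- 1,1'-Thiocarbonyldiimidazole (DMAP, toluene, 90 °C) derivatises only the secondary alcohol and gives the imidazolylthiocarbonate F5.
- Barton–McCombie reduction (Bu3SnH, AIBN, toluene, reflux) comes back at 16.

**Further compounds**

F1 | step 10 | 3'β-hydroxy-4'-ketone (acyloin, five-membered ring kept) | O=C(CC[C@@H]1[C@@]2(C)CCCC(C)(C)[C@@H]2CC[C@]1(C)O)[C@]1(O)CC[C@@]2(C)C1=CCCC23OCCO3
F2 | step 10 | ring-expanded α-ketol (3'-oxo, 4'β-OH, 4'α-chain, C5'=C6') | C1=C2[C@](O)(CC[C@@H]3[C@@]4(C)CCCC(C)(C)[C@@H]4CC[C@]3(C)O)C(=O)CC[C@]2(C)C2(CC1)OCCO2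
F3 | step 10 | 4'-acetate of F2 | C1=C2[C@](OC(C)=O)(CC[C@@H]3[C@@]4(C)CCCC(C)(C)[C@@H]4CC[C@]3(C)O)C(=O)CC[C@]2(C)C2(CC1)OCCO2
F4 | step 12 | 3'β-alcohol from 15 | C1C[C@H]2[C@@](C)(CC[C@@H]3[C@@]4(C)CCCC(C)(C)[C@@H]4CC[C@]3(C)O)[C@@H](O)CC[C@]2(C)C2(C1)OCCO2
F5 | step 12 | 3'β-O-(imidazol-1-ylthiocarbonyl) derivative of F4 | C1C[C@H]2[C@@](C)(CC[C@@H]3[C@@]4(C)CCCC(C)(C)[C@@H]4CC[C@]3(C)O)[C@@H](OC(=S)n5ccnc5)CC[C@]2(C)C2(C1)OCCO2
F6 | step 17 | C9' spiro-epoxide (O β, CH2 α) | CC1=CC[C@H]2[C@@](C)(CC[C@@H]3[C@@]4(C)CCCC(C)(C)[C@@H]4CC[C@]3(C)O)CCC[C@]2(C)[C@]15CO5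
F7 | step 17 | 9'β-carbaldehyde | CC1=CC[C@H]2[C@@](C)(CC[C@@H]3[C@@]4(C)CCCC(C)(C)[C@@H]4CC[C@]3(C)O)CCC[C@]2(C)[C@H]1C=O
F8 | step 17 | C11' benzylic alcohol (carbinol centre undefined) | CC1=CC[C@H]2[C@@](C)(CC[C@@H]3[C@@]4(C)CCCC(C)(C)[C@@H]4CC[C@]3(C)O)CCC[C@]2(C)[C@H]1C(O)c1cc(OC)ccc1OC
F9 | step 17 | C11' O-(imidazol-1-ylthiocarbonyl) derivative of F8 | CC1=CC[C@H]2[C@@](C)(CC[C@@H]3[C@@]4(C)CCCC(C)(C)[C@@H]4CC[C@]3(C)O)CCC[C@]2(C)[C@H]1C(OC(=S)n1ccnc1)c1cc(OC)ccc1OC
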